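## Retrosynthetic overview
1. The target is the (2S)-chromene carrying a (1R,3R)-cyclohexane. The last disconnection is the O1–C2 bond of the pyran ring. It leads back to a vinylogous ortho-quinone methide that is closed under chiral Brønsted acid control, and this comes from an E-enal plus symmetric 4,5,6-trimethoxyresorcinol (one free ring carbon, two equivalent OH groups).
2. The E-enal comes from a terminal alkyne by methylalumination, hydroxymethylation and oxidation. The exocyclic CH2 comes from a hindered ketone by Peterson olefination.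
3. The alkynyl ketone comes from Eschenmoser–Tanabe fragmentation of a bicyclic epoxy ketone. The temporary second carbocycle serves only to fix the 1,3-trans dimethyl relation thermodynamically.
4. The octalone comes from 2,6-dimethylcyclohexanone and methyl vinyl ketone through the (S)-1-phenylethylamine imine, which sets the quaternary centre. The resorcinol comes from 1,2,3-trimethoxybenzene by dibromination and hydroxylation.
5. Ring order: the cyclohexane and the arene are bought, the temporary enone ring is made in step 2 and cleaved in step 4, and the pyran ring is formed last in step 10.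

Assumption: the sense of induction of the new step 10 cannot be known in advance. The (R)-acid is written as giving 2S; the (S)-acid is used if the opposite is found, because the side-chain stereocentres are too remote to interfere.

## Route

Step 1
Reactants: 1 2,6-dimethylcyclohexanone (commercial cis/trans mixture); 2 (S)-1-phenylethylamine; 3 methyl vinyl ketone
Product: 6 (2R)-2,6-dimethyl-2-(3-oxobutyl)cyclohexan-1-one (C6 epimer mixture), via ketimine 4 (not isolated), via Michael adduct imine 5 (not isolated)
Conditions: 2 (1.05 equiv), p-TsOH·H2O (1 mol %), toluene, reflux, Dean–Stark, 24 h; concentrate; 3 (1.3 equiv), THF, 40 °C, 3 d; then 20% aq AcOH, rt, 2 h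
Reagents that add atoms: water, O
Why: Deracemising aza-ene-type Michael addition of a chiral ketimine (d'Angelo reaction), in which the tetrasubstituted secondary enamine tautomer of 4 adds to 3 in a compact cyclic transition state on the face away from the phenyl group of the (S)-auxiliary, setting the quaternary carbon as R (same sense as the 2-methylcyclohexanone case, typically at least 90% ee) while C6 is corrected in step 2.

Step 2
Reactants: 6 (2R)-2,6-dimethyl-2-(3-oxobutyl)cyclohexan-1-one
Product: 8 (4aR,8R)-4a,8-dimethyl-4,4a,5,6,7,8-hexahydronaphthalen-2(3H)-one, via aldol ketol 7 (not isolated)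
Conditions: NaOMe (1.0 equiv), MeOH, rt then 60 °C, 6 h
Reagents that add atoms: none
Why: Intramolecular aldol condensation (second half of a Robinson annulation) in which C8 epimerises through the extended dienolate and settles equatorial and trans to the axial angular methyl, because the cis isomer has a 1,3-diaxial Me/Me contact (as in the 6β-to-6α methyl equilibration of steroidal 4-en-3-ones), which sets C8 as R.

Step 3
Reactants: 8 (4aR,8R)-4a,8-dimethyl-4,4a,5,6,7,8-hexahydronaphthalen-2(3H)-one
Product: 9 (4aR,8R)-1,8a-epoxy-4a,8-dimethyloctahydronaphthalen-2(1H)-one (epoxide diastereomer mixture)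
Conditions: 30% aq H2O2 (4 equiv), 4 M aq NaOH (0.5 equiv), MeOH, 0 °C to rt
Reagents that add atoms: hydrogen peroxide, OO
Why: Weitz–Scheffer nucleophilic epoxidation of the enone, where both new epoxide centres are erased in step 4 so the facial ratio does not matter, and C8 is no longer acidic once the enone is consumed.

Step 4
Reactants: 9 (4aR,8R)-1,8a-epoxy-4a,8-dimethyloctahydronaphthalen-2(1H)-one; 10 p-toluenesulfonyl hydrazide
Product: 12 (2R,6R)-2-(but-3-yn-1-yl)-2,6-dimethylcyclohexan-1-one, via epoxy tosylhydrazone 11 (not isolated)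
Conditions: 10 (1.05 equiv), AcOH/CH2Cl2 1:1, −20 °C to rt, 6 h
Reagents that add atoms: none
Why: Eschenmoser–Tanabe fragmentation, in which the epoxy tosylhydrazone opens to an alkoxy azoalkene that loses N2 and sulfinate and cleaves C1–C8a into ring ketone plus terminal alkyne, creating no new stereocentre and leaving the alpha-methine (C6, R) untouched in the cold, weakly acidic medium.

Step 5
Reactants: 12 (2R,6R)-2-(but-3-yn-1-yl)-2,6-dimethylcyclohexan-1-one
Product: 14 (1R,3R)-1-(but-3-yn-1-yl)-1,3-dimethyl-2-methylidenecyclohexane, via beta-hydroxysilane 13 (not isolated)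
Conditions: Me3SiCH2Li (3 equiv), THF/pentane, −78 to 0 °C; H2O quench; crude 13, 48% aq HF (2 equiv), MeCN, 0 °C, 30 min
Reagents that add atoms: (trimethylsilyl)methyllithium, [Li]C[Si](C)(C)C
Why: Peterson olefination, in which the weakly basic, strongly nucleophilic silylmethyllithium adds to the hindered ketone (one equivalent is used by the alkyne C–H) and acid-induced loss of silanol equivalents from the strained tertiary carbinol gives the methylene without passing through an equilibrating enolate, so C3 stays R.

Step 6
Reactants: 14 (1R,3R)-1-(but-3-yn-1-yl)-1,3-dimethyl-2-methylidenecyclohexane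
Product: 17 (2E)-5-[(1R,3R)-1,3-dimethyl-2-methylidenecyclohexyl]-3-methylpent-2-en-1-ol, via alkenylalane 15 (not isolated), via lithium alanate 16 (not isolated)
Conditions: Me3Al (2.5 equiv), Cp2ZrCl2 (0.25 equiv), CH2Cl2, 0 °C to rt, 12 h; strip volatiles, hexane; n-BuLi (1.0 equiv), THF, −78 to 0 °C; (CH2O)n (5 equiv), rt; H2O work-up
Reagents that add atoms: trimethylaluminium, C[Al](C)C; paraformaldehyde (as formaldehyde), C=O
Why: Negishi zirconium-catalysed methylalumination adds Me and Al syn across the terminal alkyne (about 95:5 regioselectivity, over 98% E), the alanate is hydroxymethylated with retention, and the hindered 1,1-disubstituted alkene is inert.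

Step 7
Reactants: 17 (2E)-5-[(1R,3R)-1,3-dimethyl-2-methylidenecyclohexyl]-3-methylpent-2-en-1-ol
Product: 18 (2E)-5-[(1R,3R)-1,3-dimethyl-2-methylidenecyclohexyl]-3-methylpent-2-enal
Conditions: TEMPO (10 mol %), PhI(OAc)2 (1.1 equiv), CH2Cl2, 0 °C to rt, 3 h
Reagents that add atoms: none
Why: Oxoammonium (TEMPO/PhI(OAc)2) oxidation is selective for the primary allylic alcohol and, as with geraniol and nerol, does not isomerise the E alkene or touch the exocyclic methylene.

Step 8
Reactants: 19 1,2,3-trimethoxybenzene
Product: 20 1,5-dibromo-2,3,4-trimethoxybenzene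
Conditions: NBS (2.1 equiv), MeCN, 0 °C to rt, 12 h
Reagents that add atoms: N-bromosuccinimide, O=C1CCC(=O)N1Br
Why: Electrophilic aromatic bromination, where each bromine enters ortho to one outer methoxy group and para to the other, while the remaining position is activated only by the twisted central methoxy group and stays free.

Step 9
Reactants: 20 1,5-dibromo-2,3,4-trimethoxybenzene
Product: 21 4,5,6-trimethoxybenzene-1,3-diol
Conditions: Cu(acac)2 (5 mol %), N,N'-bis(4-hydroxy-2,6-dimethylphenyl)oxalamide (5 mol %), LiOH·H2O (4.5 equiv), DMSO/H2O 4:1, 100 °C, argon; then 1 M HCl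
Reagents that add atoms: lithium hydroxide, [Li+].[OH-]
Why: Ullmann-type copper-catalysed hydroxylation of both C–Br bonds, where the oxalamide ligand lets electron-rich ortho-substituted bromides react and exclusion of air protects the electron-rich diol.

Step 10
Reactants: 18 (2E)-5-[(1R,3R)-1,3-dimethyl-2-methylidenecyclohexyl]-3-methylpent-2-enal; 21 4,5,6-trimethoxybenzene-1,3-diol
Product: 24 (2S)-2-{2-[(1R,3R)-1,3-dimethyl-2-methylidenecyclohexyl]ethyl}-6,7,8-trimethoxy-2-methyl-2H-chromen-5-ol, via benzylic alcohol 22 (not isolated), via ortho-quinone methide 23 (not isolated)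
Conditions: (R)-3,3'-bis(2,4,6-triisopropylphenyl)-1,1'-binaphthyl-2,2'-diyl N-triflylphosphoramide (10 mol %), 21 (1.2 equiv), 5 Å MS, toluene, −30 °C, dark, argon, 48 h; Et3N quench at −30 °C
Reagents that add atoms: none
Why: Proposed new method: a catalytic asymmetric dehydrative chromene annulation in which the confined chiral Brønsted acid first promotes Friedel–Crafts hydroxyalkylation of the only free ring carbon of symmetric 21 by the carbonyl of 18, then ionises the doubly activated alcohol 22 to the O-protonated form of 23 held as a hydrogen-bonded contact ion pair, so that the stereodetermining O1–C2 closure (a disrotatory oxa-6π electrocyclisation, equivalently an intramolecular allylic etherification) occurs inside the chiral pocket, where the fixed E geometry of the terminal alkene ties the catalyst-selected helical twist of the s-cis dienone to one face of C2 and sets it as S; either ortho oxygen gives the same constitution after proton shuttling, no aromatic C–H is left for over-reaction, and the unactivated exocyclic alkene is not protonated at this acidity and temperature; the closest known reaction types are the non-selective amine-salt-mediated resorcinol/citral Knoevenagel–oxa-6π annulation and the chiral N-triflylphosphoramide-catalysed intramolecular allylic substitution giving 2-aryl-2-methyl-2H-chromenes, neither shown enantioselectively for 2,2-dialkyl chromenes or in intermolecular form.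

## Compound list
1 | 2,6-dimethylcyclohexanone (cis/trans mixture) | CC1CCCC(C)C1=O | starting material
2 | (S)-1-phenylethylamine | C[C@H](N)c1ccccc1 | starting material
3 | methyl vinyl ketone | C=CC(C)=O | starting material
4 | 2,6-dimethyl-N-[(1S)-1-phenylethyl]cyclohexan-1-imine | C[C@@H](c1ccccc1)N=C2C(C)CCCC2C | intermediate
5 | 4-{(1R)-1,3-dimethyl-2-[(1S)-1-phenylethylimino]cyclohexyl}butan-2-one | C[C@@H](c1ccccc1)N=C2C(C)CCC[C@]2(C)CCC(C)=O | intermediate
6 | (2R)-2,6-dimethyl-2-(3-oxobutyl)cyclohexan-1-one (C6 epimer mixture) | O=C1C(C)CCC[C@]1(C)CCC(C)=O | intermediate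
7 | (4aR)-8a-hydroxy-4a,8-dimethyloctahydronaphthalen-2(1H)-one | O=C3CC1(O)C(C)CCC[C@]1(C)CC3 | intermediate
8 | (4aR,8R)-4a,8-dimethyl-4,4a,5,6,7,8-hexahydronaphthalen-2(3H)-one | O=C3C=C1[C@H](C)CCC[C@]1(C)CC3 | intermediate
9 | (4aR,8R)-1,8a-epoxy-4a,8-dimethyloctahydronaphthalen-2(1H)-one (epoxide diastereomer mixture) | O=C3C4OC14[C@H](C)CCC[C@]1(C)CC3 | intermediate
10 | p-toluenesulfonyl hydrazide | Cc1ccc(cc1)S(=O)(=O)NN | starting material
11 | tosylhydrazone of 9 | Cc1ccc(cc1)S(=O)(=O)NN=C3C4OC14[C@H](C)CCC[C@]1(C)CC3 | intermediate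
12 | (2R,6R)-2-(but-3-yn-1-yl)-2,6-dimethylcyclohexan-1-one | O=C1[C@H](C)CCC[C@]1(C)CCC#C | intermediate
13 | (2R,6R)-2-(but-3-yn-1-yl)-2,6-dimethyl-1-[(trimethylsilyl)methyl]cyclohexan-1-ol | C[Si](C)(C)CC1(O)[C@H](C)CCC[C@]1(C)CCC#C | intermediate
14 | (1R,3R)-1-(but-3-yn-1-yl)-1,3-dimethyl-2-methylidenecyclohexane | C=C1[C@H](C)CCC[C@]1(C)CCC#C | intermediate
15 | {(1E)-4-[(1R,3R)-1,3-dimethyl-2-methylidenecyclohexyl]-2-methylbut-1-en-1-yl}dimethylalane | C=C1[C@H](C)CCC[C@]1(C)CC/C(C)=C/[Al](C)C | intermediate
16 | lithium butyl{(1E)-4-[(1R,3R)-1,3-dimethyl-2-methylidenecyclohexyl]-2-methylbut-1-en-1-yl}dimethylalanate | [Li+].C=C1[C@H](C)CCC[C@]1(C)CC/C(C)=C/[Al-](C)(C)CCCC | intermediate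
17 | (2E)-5-[(1R,3R)-1,3-dimethyl-2-methylidenecyclohexyl]-3-methylpent-2-en-1-ol | C=C1[C@H](C)CCC[C@]1(C)CC/C(C)=C/CO | intermediate
18 | (2E)-5-[(1R,3R)-1,3-dimethyl-2-methylidenecyclohexyl]-3-methylpent-2-enal | C=C1[C@H](C)CCC[C@]1(C)CC/C(C)=C/C=O | intermediate
19 | 1,2,3-trimethoxybenzene | COc1cccc(OC)c1OC | starting material
20 | 1,5-dibromo-2,3,4-trimethoxybenzene | COc1c(Br)cc(Br)c(OC)c1OC | intermediate
21 | 4,5,6-trimethoxybenzene-1,3-diol | COc1c(O)cc(O)c(OC)c1OC | intermediate
22 | 2-{(2E)-5-[(1R,3R)-1,3-dimethyl-2-methylidenecyclohexyl]-1-hydroxy-3-methylpent-2-en-1-yl}-4,5,6-trimethoxybenzene-1,3-diol | C=C1[C@H](C)CCC[C@]1(C)CC/C(C)=C/C(O)c1c(O)c(OC)c(OC)c(OC)c1O | intermediate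
23 | 6-{(2E)-5-[(1R,3R)-1,3-dimethyl-2-methylidenecyclohexyl]-3-methylpent-2-en-1-ylidene}-5-hydroxy-2,3,4-trimethoxycyclohexa-2,4-dien-1-one | C=C1[C@H](C)CCC[C@]1(C)CC/C(C)=C/C=C1C(=O)C(OC)=C(OC)C(OC)=C1O | intermediate
24 | (2S)-2-{2-[(1R,3R)-1,3-dimethyl-2-methylidenecyclohexyl]ethyl}-6,7,8-trimethoxy-2-methyl-2H-chromen-5-ol | C=C1[C@H](C)CCC[C@]1(C)CC[C@@]1(C)C=Cc2c(O)c(OC)c(OC)c(OC)c2O1 | target

## Step count and risks
Total steps: 10, with no protecting groups. Longest linear sequence: 8 (steps 1 to 7, then 10).

**Step 10 (proposed new step).**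
- Risk: the catalyst may discriminate poorly between methyl and the CH2CH2 chain at C2. The product ether may re-ionise reversibly and epimerise C2. The acid may isomerise the enal.
- Fallback (known chemistry), from 18 and 21 back to 24: heat 18 and 21 with ethylenediammonium diacetate (10 mol %) in toluene at 90 °C, the established non-selective Knoevenagel/oxa-6π chromene annulation. This gives a roughly 1:1 mixture of 24 and its C2 epimer (2R)-2-{2-[(1R,3R)-1,3-dimethyl-2-methylidenecyclohexyl]ethyl}-6,7,8-trimethoxy-2-methyl-2H-chromen-5-ol F1. The two are diastereomers and are separated by preparative SFC on a polysaccharide chiral stationary phase. F1 is recycled by 365 nm irradiation in toluene, which reopens the pyran ring to 23 and lets it close again unselectively, and the mixture is separated once more.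

**Step 5.**
- Risk: addition of the silylmethyl nucleophile to a ketone flanked by a quaternary and a tertiary carbon may be slow, and enolisation may compete.

**Step 9.**
- Risk: the second C–Br bond sits on an even more electron-rich bromophenoxide and may react slowly. The diol dianion is air-sensitive at 100 °C.
- Fallback, from 20 back to 21: go through carbon–boron bonds instead of direct C–O coupling. Miyaura borylation (B2pin2 2.4 equiv, PdCl2(dppf) 5 mol %, KOAc, dioxane, 90 °C) gives 2,2'-(4,5,6-trimethoxybenzene-1,3-diyl)bis(4,4,5,5-tetramethyl-1,3,2-dioxaborolane) F2. Mild oxidation (NaBO3·4H2O, THF/H2O, rt) then gives 21.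

## Further compounds
F1 | step 10 | (2R)-2-{2-[(1R,3R)-1,3-dimethyl-2-methylidenecyclohexyl]ethyl}-6,7,8-trimethoxy-2-methyl-2H-chromen-5-ol | C=C1[C@H](C)CCC[C@]1(C)CC[C@]1(C)C=Cc2c(O)c(OC)c(OC)c(OC)c2O1
F2 | step 9 | 2,2'-(4,5,6-trimethoxybenzene-1,3-diyl)bis(4,4,5,5-tetramethyl-1,3,2-dioxaborolane) | COc1c(B2OC(C)(C)C(C)(C)O2)cc(B2OC(C)(C)C(C)(C)O2)c(OC)c1OC
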